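**Plan**
- Retrosynthesis: cut the C3–O ester bond first (SN2 by the dienoic acid with inversion), then take back C3–H, C4a–H and C8a–H to an 8a-hydroxy-Δ4(4a)-3-ketone, and open this through N1–C8a to a furan.
- Enabling feature: C3–C4–C4a–C8a of the piperidine ring is a four-carbon chain with O on C3 and N on C8a, and its C4a–C8a bond is shared with the carbocycle. It is therefore the C2–C3–C3a–C7a unit of a 4,5,6,7-tetrahydro-1-benzofuran that carries C2(Me)–N as a 1-aminoethyl arm. Oxidative ring expansion of the five-membered furan ring (aza-Achmatowicz) gives the six-membered nitrogen ring.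
- Forward order: side-chain bromide → three-component conjugate addition/allylation on cyclohexenone (carbocycle with C5) → furan ring → acetyl arm and amine → ring expansion closes the piperidine → three reductions → ester → deprotection.
- Stereochemistry: C5' from (R)-1,2-epoxypentane; C5 from the copper–ferrocenyl diphosphine catalyst; C2 from (S)-tert-butanesulfinamide; C8a, C4a and C3 by relay (hydride and hydrogen enter opposite the axial C2 methyl and the C5 chain; C3 is inverted in the esterification).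

Key step: step 10

Assumption: the hemiaminal carbon C8a of 24 should form as a mixture of epimers and is written without configuration, because it becomes trigonal again in step 11. Target positions use decahydroquinoline numbering (N1, C2 … C8a); TBS = tert-butyldimethylsilyl.

**Step 1**
Reactants: 1 (R)-2-propyloxirane; 2 allylmagnesium bromide
Product: 3 (5R)-oct-1-en-5-ol
Conditions: CuI (copper iodide, 10 mol%), THF, −30 → 0 °C; aq. NH4Cl
Reagents that add atoms: none
Why: Copper-catalysed SN2 opening of the terminal epoxide at its CH2 carbon by the Grignard reagent leaves the C–O stereocentre untouched, so the (R) epoxide gives the (R) alcohol.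

**Step 2**
Reactants: 3 (5R)-oct-1-en-5-ol
Product: 4 tert-butyl(dimethyl){[(5R)-oct-1-en-5-yl]oxy}silane
Conditions: TBSCl, imidazole, DMF, rt
Reagents that add atoms: tert-butyldimethylsilyl chloride CC(C)(C)[Si](C)(C)Cl
Why: Standard imidazole-promoted silylation of a secondary alcohol; the ether must survive organometallic, oxidative and mild acidic steps and fall off with the carbamate at the end.

**Step 3**
Reactants: 4 tert-butyl(dimethyl){[(5R)-oct-1-en-5-yl]oxy}silane
Product: 6 (5R)-5-(TBSO)octan-1-ol, via B-alkyl-9-BBN 5 (not isolated)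
Conditions: 9-BBN-H (0.5 M in THF), THF, 0 °C → rt; then aq. NaOH, H2O2, 0 °C → rt
Reagents that add atoms: 9-borabicyclo[3.3.1]nonane B1C2CCCC1CCC2 (boron and bicyclic ring of intermediate 5 only); hydrogen peroxide OO
Why: Anti-Markovnikov hydroboration of the terminal alkene followed by oxidation of the C–B bond with retention gives the primary alcohol without touching the stereocentre or the silyl ether (Brown hydroboration–oxidation).

**Step 4**
Reactants: 6 (5R)-5-(TBSO)octan-1-ol
Product: 7 {[(4R)-8-bromooctan-4-yl]oxy}(tert-butyl)dimethylsilane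
Conditions: CBr4, PPh3, CH2Cl2, 0 °C → rt
Reagents that add atoms: carbon tetrabromide BrC(Br)(Br)Br
Why: Appel bromination converts the primary alcohol into the bromide under neutral conditions through an oxyphosphonium ion, leaving the secondary silyl ether intact.

**Step 5**
Reactants: 7 {[(4R)-8-bromooctan-4-yl]oxy}(tert-butyl)dimethylsilane; 8 cyclohex-2-en-1-one; 9 allyl iodide
Product: 12 (2R,3S)-3-[(5R)-5-(TBSO)octyl]-2-(prop-2-en-1-yl)cyclohexan-1-one, via Grignard reagent 10 (not isolated), via bromomagnesium enolate 11 (not isolated)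
Conditions: Mg turnings (I2 cat.), Et2O, rt → reflux; the solution of 10 added to 8, CuCl (5 mol%), TaniaPhos ligand [1-(diphenylphosphino)-2-{(dimethylamino)[2-(diphenylphosphino)phenyl]methyl}ferrocene, single enantiomer, the antipode that gives the 3S ketone, 6 mol%], Et2O, 0 °C; then 9 (3 equiv), DMPU, −30 → 0 °C; aq. NH4Cl
Reagents that add atoms: magnesium [Mg] (magnesium of intermediates 10 and 11 only)
Why: Copper-catalysed asymmetric conjugate addition of a primary alkyl Grignard reagent to cyclohexenone with a ferrocenyl diphosphine ligand sets the (3S) centre (future C5) by catalyst control, and the regiodefined bromomagnesium enolate 11, activated by the polar cosolvent, is then C-allylated at C2 trans to the new chain (three-component conjugate addition–enolate alkylation).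

**Step 6**
Reactants: 12 (2R,3S)-3-[(5R)-5-(TBSO)octyl]-2-(prop-2-en-1-yl)cyclohexan-1-one
Product: 14 (4S)-4-[(5R)-5-(TBSO)octyl]-4,5,6,7-tetrahydro-1-benzofuran, via keto aldehyde 13 (not isolated)
Conditions: O3, CH2Cl2, −78 °C; PPh3, −78 °C → rt; then PPTS (10 mol%), toluene, 60 °C
Reagents that add atoms: ozone O=[O+][O-] (aldehyde oxygen of intermediate 13)
Why: Ozonolysis gives the 1,4-keto aldehyde 13, which cyclodehydrates under mild acid to the furan (Paal–Knorr furan synthesis); the allyl-bearing carbon becomes trigonal and the chain-bearing centre is not enolisable.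

**Step 7**
Reactants: 14 (4S)-4-[(5R)-5-(TBSO)octyl]-4,5,6,7-tetrahydro-1-benzofuran; 15 N-methoxy-N-methylacetamide
Product: 17 1-{(4S)-4-[(5R)-5-(TBSO)octyl]-4,5,6,7-tetrahydro-1-benzofuran-2-yl}ethan-1-one, via 2-furyllithium 16 (not isolated)
Conditions: n-BuLi, THF, −78 → 0 °C; then 15, −78 °C → rt; aq. NH4Cl
Reagents that add atoms: n-butyllithium CCCC[Li] (lithium of intermediate 16 only)
Why: Lithiation at the only free α-position of the furan and acylation with a Weinreb amide, whose chelated tetrahedral intermediate stops the reaction at the ketone.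

**Step 8**
Reactants: 17 1-{(4S)-4-[(5R)-5-(TBSO)octyl]-4,5,6,7-tetrahydro-1-benzofuran-2-yl}ethan-1-one; 18 (S)-2-methylpropane-2-sulfinamide
Product: 20 (S)-N-[(1S)-1-{(4S)-4-[(5R)-5-(TBSO)octyl]-4,5,6,7-tetrahydro-1-benzofuran-2-yl}ethyl]-2-methylpropane-2-sulfinamide, via sulfinyl ketimine 19 (not isolated)
Conditions: Ti(OEt)4, THF, 70 °C; then NaBH4, −48 °C; brine, Celite
Reagents that add atoms: none
Why: Ellman one-pot reductive amination; hydride is delivered to the (E)-ketimine 19 through the six-membered chelate on the face syn to the sulfinyl oxygen, so the (S)-sulfinyl group should set the (S) carbinamine centre (future C2), and the minor diastereomer is removable by chromatography.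

**Step 9**
Reactants: 20 (S)-N-[(1S)-1-{(4S)-4-[(5R)-5-(TBSO)octyl]-4,5,6,7-tetrahydro-1-benzofuran-2-yl}ethyl]-2-methylpropane-2-sulfinamide
Product: 22 tert-butyl N-[(1S)-1-{(4S)-4-[(5R)-5-(TBSO)octyl]-4,5,6,7-tetrahydro-1-benzofuran-2-yl}ethyl]carbamate, via ammonium chloride 21 (not isolated)
Conditions: HCl (4 M in dioxane, 2 equiv), MeOH, 0 °C, short contact; concentrate; then Boc2O, Et3N, CH2Cl2, rt
Reagents that add atoms: di-tert-butyl dicarbonate CC(C)(C)OC(=O)OC(=O)OC(C)(C)C; hydrogen chloride Cl (chloride of intermediate 21 only)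
Why: Acidic methanolysis of the S–N bond is fast at 0 °C, where the secondary silyl ether is expected to survive, and the amine is then converted into the carbamate needed for the ring expansion and for acid-only final deprotection.

**Step 10**
Reactants: 22 tert-butyl N-[(1S)-1-{(4S)-4-[(5R)-5-(TBSO)octyl]-4,5,6,7-tetrahydro-1-benzofuran-2-yl}ethyl]carbamate
Product: 24 tert-butyl (2S,5S)-8a-hydroxy-2-methyl-3-oxo-5-[(5R)-5-(TBSO)octyl]-3,5,6,7,8,8a-hexahydroquinoline-1(2H)-carboxylate (C8a epimers), via Z-ene-dione 23 (not isolated)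
Conditions: mCPBA (1.2 equiv), CH2Cl2, 0 °C; aq. NaHCO3/Na2S2O3
Reagents that add atoms: 3-chloroperoxybenzoic acid OOC(=O)c1cccc(Cl)c1
Why: The peracid epoxidises the electron-rich furan at the C2=C3 bond and the epoxide opens to the (Z)-ene-1,4-dione 23, whose carbamate nitrogen adds to the cyclohexanone carbonyl, so the five-membered furan ring is expanded to the six-membered dihydropyridinone ring (aza-Achmatowicz rearrangement of an N-protected furfurylamine, the closest known reaction type). The single ring closure is a 6-exo-trig attack of nitrogen on the C8a carbonyl, made possible because the Z geometry inherited from the furan holds N and C8a within reach. The only new stereocentre is the hemiaminal carbon C8a, formed reversibly under thermodynamic control and erased in step 11; C2 and C5 are carried through unchanged. The step needs chemoselective oxidation of the furan, secured because the trialkylfuran is the only π-nucleophile beside an inert carbamate and silyl ether, and it needs C2 (now α to a ketone) to keep its configuration, secured by low temperature and the absence of base. One operation thus turns a flat tetrahydrobenzofuran into the complete bicyclic skeleton with oxygen at C3, nitrogen at C8a and an enone plus hemiaminal as handles for the relay of stereochemistry.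

**Step 11**
Reactants: 24 tert-butyl (2S,5S)-8a-hydroxy-2-methyl-3-oxo-5-[(5R)-5-(TBSO)octyl]-3,5,6,7,8,8a-hexahydroquinoline-1(2H)-carboxylate
Product: 26 tert-butyl (2S,5S,8aR)-2-methyl-3-oxo-5-[(5R)-5-(TBSO)octyl]-3,5,6,7,8,8a-hexahydroquinoline-1(2H)-carboxylate, via N-acyliminium ion 25 (not isolated)
Conditions: Et3SiH, BF3·OEt2, CH2Cl2, −78 → −30 °C; aq. NaHCO3
Reagents that add atoms: none
Why: Ionic (Kishi-type) reduction: the tertiary hemiaminal ionises to the N-acyliminium ion 25 and the silane adds hydride axially at C8a on the face opposite the C2 methyl (held pseudoaxial by A1,3 strain with the carbamate) and opposite the C5 chain, giving the 2,8a-cis (8aR) centre.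

**Step 12**
Reactants: 26 tert-butyl (2S,5S,8aR)-2-methyl-3-oxo-5-[(5R)-5-(TBSO)octyl]-3,5,6,7,8,8a-hexahydroquinoline-1(2H)-carboxylate
Product: 27 tert-butyl (2S,4aS,5S,8aR)-2-methyl-3-oxo-5-[(5R)-5-(TBSO)octyl]octahydroquinoline-1(2H)-carboxylate
Conditions: H2 (1 atm), Pd/C (10% palladium on carbon), EtOAc, rt
Reagents that add atoms: none
Why: Heterogeneous hydrogenation of the C4=C4a enone from the face opposite the axial C2 methyl, the C8 methylene and the C5 chain should place H4a cis to H8a and H5, giving the cis ring fusion (4aS).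

**Step 13**
Reactants: 27 tert-butyl (2S,4aS,5S,8aR)-2-methyl-3-oxo-5-[(5R)-5-(TBSO)octyl]octahydroquinoline-1(2H)-carboxylate
Product: 28 tert-butyl (2S,3S,4aS,5S,8aR)-3-hydroxy-2-methyl-5-[(5R)-5-(TBSO)octyl]octahydroquinoline-1(2H)-carboxylate
Conditions: NaBH4, MeOH, −20 °C
Reagents that add atoms: none
Why: Borohydride attacks the C3 ketone axially from the open face anti to the axial C2 methyl, as in reductions of N-acyl 2-alkylpiperidin-3-ones, giving the equatorial 2,3-cis (3S) alcohol.

**Step 14**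
Reactants: 29 (2E)-hex-2-enal; 30 malonic acid
Product: 32 (2E,4E)-octa-2,4-dienoic acid, via alkylidenemalonic acid 31 (not isolated)
Conditions: pyridine, piperidine (cat.), 90 °C; aq. HCl
Reagents that add atoms: none
Why: Knoevenagel–Doebner condensation; decarboxylation of 31 gives the conjugated acid with the thermodynamically favoured E geometry at the new double bond.

**Step 15**
Reactants: 28 tert-butyl (2S,3S,4aS,5S,8aR)-3-hydroxy-2-methyl-5-[(5R)-5-(TBSO)octyl]octahydroquinoline-1(2H)-carboxylate; 32 (2E,4E)-octa-2,4-dienoic acid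
Product: 33 tert-butyl (2S,3R,4aS,5S,8aR)-2-methyl-3-{[(2E,4E)-octa-2,4-dienoyl]oxy}-5-[(5R)-5-(TBSO)octyl]octahydroquinoline-1(2H)-carboxylate
Conditions: PPh3, DIAD, THF, 0 °C → rt
Reagents that add atoms: none
Why: Mitsunobu esterification: the carboxylate displaces the equatorial oxyphosphonium group at C3 by SN2 with inversion, installing the ester and the 2,3-trans (3R) configuration in one operation; an equatorial leaving group has no anti-periplanar hydrogen, which disfavours elimination.

**Step 16**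
Reactants: 33 tert-butyl (2S,3R,4aS,5S,8aR)-2-methyl-3-{[(2E,4E)-octa-2,4-dienoyl]oxy}-5-[(5R)-5-(TBSO)octyl]octahydroquinoline-1(2H)-carboxylate
Product: 34 lepadin H
Conditions: TFA/CH2Cl2/H2O (10:10:1), 0 °C → rt; cold aq. NaHCO3
Reagents that add atoms: none
Why: Acidolysis removes the tert-butyl carbamate (loss of the tert-butyl cation, then decarboxylation) and hydrolyses the silyl ether, while the dienoate ester is stable to acid.

**Compound list**
1 | (R)-2-propyloxirane [(R)-1,2-epoxypentane] | CCC[C@@H]1CO1 | starting material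
2 | allylmagnesium bromide | C=CC[Mg]Br | starting material
3 | (5R)-oct-1-en-5-ol | C=CCC[C@H](O)CCC | intermediate
4 | tert-butyl(dimethyl){[(5R)-oct-1-en-5-yl]oxy}silane | C=CCC[C@H](O[Si](C)(C)C(C)(C)C)CCC | intermediate
5 | 9-[(5R)-5-(TBSO)octyl]-9-borabicyclo[3.3.1]nonane | CCC[C@@H](O[Si](C)(C)C(C)(C)C)CCCCB1C2CCCC1CCC2 | intermediate (not isolated)
6 | (5R)-5-(TBSO)octan-1-ol | OCCCC[C@H](O[Si](C)(C)C(C)(C)C)CCC | intermediate
7 | {[(4R)-8-bromooctan-4-yl]oxy}(tert-butyl)dimethylsilane | BrCCCC[C@H](O[Si](C)(C)C(C)(C)C)CCC | intermediate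
8 | cyclohex-2-en-1-one | O=C1C=CCCC1 | starting material
9 | allyl iodide (3-iodoprop-1-ene) | C=CCI | starting material
10 | [(5R)-5-(TBSO)octyl]magnesium bromide | Br[Mg]CCCC[C@H](O[Si](C)(C)C(C)(C)C)CCC | intermediate (not isolated)
11 | bromomagnesium (3S)-3-[(5R)-5-(TBSO)octyl]cyclohex-1-en-1-olate | Br[Mg]OC1=C[C@@H](CCCC[C@H](O[Si](C)(C)C(C)(C)C)CCC)CCC1 | intermediate (not isolated)
12 | (2R,3S)-3-[(5R)-5-(TBSO)octyl]-2-(prop-2-en-1-yl)cyclohexan-1-one | O=C1CCC[C@H](CCCC[C@H](O[Si](C)(C)C(C)(C)C)CCC)[C@H]1CC=C | intermediate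
13 | 2-{(1R,2S)-2-[(5R)-5-(TBSO)octyl]-6-oxocyclohexyl}acetaldehyde | O=C1CCC[C@H](CCCC[C@H](O[Si](C)(C)C(C)(C)C)CCC)[C@H]1CC=O | intermediate (not isolated)
14 | (4S)-4-[(5R)-5-(TBSO)octyl]-4,5,6,7-tetrahydro-1-benzofuran | c1cc2[C@@H](CCCC[C@H](O[Si](C)(C)C(C)(C)C)CCC)CCCc2o1 | intermediate
15 | N-methoxy-N-methylacetamide | CON(C)C(C)=O | starting material
16 | {(4S)-4-[(5R)-5-(TBSO)octyl]-4,5,6,7-tetrahydro-1-benzofuran-2-yl}lithium | [Li]c1cc2[C@@H](CCCC[C@H](O[Si](C)(C)C(C)(C)C)CCC)CCCc2o1 | intermediate (not isolated)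
17 | 1-{(4S)-4-[(5R)-5-(TBSO)octyl]-4,5,6,7-tetrahydro-1-benzofuran-2-yl}ethan-1-one | CC(=O)c1cc2[C@@H](CCCC[C@H](O[Si](C)(C)C(C)(C)C)CCC)CCCc2o1 | intermediate
18 | (S)-2-methylpropane-2-sulfinamide | CC(C)(C)[S@](=O)N | starting material
19 | (S,E)-N-[1-{(4S)-4-[(5R)-5-(TBSO)octyl]-4,5,6,7-tetrahydro-1-benzofuran-2-yl}ethylidene]-2-methylpropane-2-sulfinamide | C/C(=N\[S@@](=O)C(C)(C)C)c1cc2[C@@H](CCCC[C@H](O[Si](C)(C)C(C)(C)C)CCC)CCCc2o1 | intermediate (not isolated)
20 | (S)-N-[(1S)-1-{(4S)-4-[(5R)-5-(TBSO)octyl]-4,5,6,7-tetrahydro-1-benzofuran-2-yl}ethyl]-2-methylpropane-2-sulfinamide | C[C@H](N[S@@](=O)C(C)(C)C)c1cc2[C@@H](CCCC[C@H](O[Si](C)(C)C(C)(C)C)CCC)CCCc2o1 | intermediate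
21 | (1S)-1-{(4S)-4-[(5R)-5-(TBSO)octyl]-4,5,6,7-tetrahydro-1-benzofuran-2-yl}ethan-1-aminium chloride | C[C@H]([NH3+])c1cc2[C@@H](CCCC[C@H](O[Si](C)(C)C(C)(C)C)CCC)CCCc2o1.[Cl-] | intermediate (not isolated)
22 | tert-butyl N-[(1S)-1-{(4S)-4-[(5R)-5-(TBSO)octyl]-4,5,6,7-tetrahydro-1-benzofuran-2-yl}ethyl]carbamate | C[C@H](NC(=O)OC(C)(C)C)c1cc2[C@@H](CCCC[C@H](O[Si](C)(C)C(C)(C)C)CCC)CCCc2o1 | intermediate
23 | tert-butyl N-[(2S,4Z)-4-{(2S)-2-[(5R)-5-(TBSO)octyl]-6-oxocyclohexylidene}-3-oxobutan-2-yl]carbamate | C[C@H](NC(=O)OC(C)(C)C)C(=O)/C=C1\C(=O)CCC[C@@H]1CCCC[C@H](O[Si](C)(C)C(C)(C)C)CCC | intermediate (not isolated)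
24 | tert-butyl (2S,5S)-8a-hydroxy-2-methyl-3-oxo-5-[(5R)-5-(TBSO)octyl]-3,5,6,7,8,8a-hexahydroquinoline-1(2H)-carboxylate (C8a epimers) | O=C1C=C2[C@@H](CCCC[C@H](O[Si](C)(C)C(C)(C)C)CCC)CCCC2(O)N(C(=O)OC(C)(C)C)[C@H]1C | intermediate
25 | (2S,5S)-1-(tert-butoxycarbonyl)-2-methyl-3-oxo-5-[(5R)-5-(TBSO)octyl]-2,3,5,6,7,8-hexahydroquinolin-1-ium | O=C1C=C2[C@@H](CCCC[C@H](O[Si](C)(C)C(C)(C)C)CCC)CCCC2=[N+](C(=O)OC(C)(C)C)[C@H]1C | intermediate (not isolated)
26 | tert-butyl (2S,5S,8aR)-2-methyl-3-oxo-5-[(5R)-5-(TBSO)octyl]-3,5,6,7,8,8a-hexahydroquinoline-1(2H)-carboxylate | O=C1C=C2[C@@H](CCCC[C@H](O[Si](C)(C)C(C)(C)C)CCC)CCC[C@H]2N(C(=O)OC(C)(C)C)[C@H]1C | intermediate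
27 | tert-butyl (2S,4aS,5S,8aR)-2-methyl-3-oxo-5-[(5R)-5-(TBSO)octyl]octahydroquinoline-1(2H)-carboxylate | O=C1C[C@H]2[C@@H](CCCC[C@H](O[Si](C)(C)C(C)(C)C)CCC)CCC[C@H]2N(C(=O)OC(C)(C)C)[C@H]1C | intermediate
28 | tert-butyl (2S,3S,4aS,5S,8aR)-3-hydroxy-2-methyl-5-[(5R)-5-(TBSO)octyl]octahydroquinoline-1(2H)-carboxylate | O[C@H]1C[C@H]2[C@@H](CCCC[C@H](O[Si](C)(C)C(C)(C)C)CCC)CCC[C@H]2N(C(=O)OC(C)(C)C)[C@H]1C | intermediate
29 | (2E)-hex-2-enal | CCC/C=C/C=O | starting material
30 | malonic acid | OC(=O)CC(=O)O | starting material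
31 | [(2E)-hex-2-en-1-ylidene]propanedioic acid | CCC/C=C/C=C(C(=O)O)C(=O)O | intermediate (not isolated)
32 | (2E,4E)-octa-2,4-dienoic acid | CCC/C=C/C=C/C(=O)O | intermediate
33 | tert-butyl (2S,3R,4aS,5S,8aR)-2-methyl-3-{[(2E,4E)-octa-2,4-dienoyl]oxy}-5-[(5R)-5-(TBSO)octyl]octahydroquinoline-1(2H)-carboxylate | CCC/C=C/C=C/C(=O)O[C@@H]1C[C@H]2[C@@H](CCCC[C@H](O[Si](C)(C)C(C)(C)C)CCC)CCC[C@H]2N(C(=O)OC(C)(C)C)[C@H]1C | intermediate
34 | lepadin H, (2S,3R,4aS,5S,8aR)-5-[(5R)-5-hydroxyoctyl]-2-methyldecahydroquinolin-3-yl (2E,4E)-octa-2,4-dienoate | CCC/C=C/C=C/C(=O)O[C@@H]1C[C@H]2[C@@H](CCCC[C@H](O)CCC)CCC[C@H]2N[C@H]1C | target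

**Step count and risks**
Total steps: 16. Longest linear sequence: 15 (steps 1–13, 15 and 16, from (R)-2-propyloxirane).

Steps most likely to fail:

1. Step 10. The peracid may over-oxidise the electron-rich ene-dione, and its acid by-product may cause Z-to-E isomerisation and C2 epimerisation before the weakly nucleophilic carbamate has closed onto the hindered ketone. The fallback sets out from 22 and returns at 24. Anodic oxidation of 22 in methanol (undivided cell, graphite anode, Et4NOTs, −10 °C; Clauson-Kaas-type 2,5-dimethoxylation) should give tert-butyl N-[(1S)-1-{(4S)-2,7a-dimethoxy-4-[(5R)-5-(TBSO)octyl]-2,4,5,6,7,7a-hexahydro-1-benzofuran-2-yl}ethyl]carbamate F1 as an isolable masked ene-dione. Mild hydrolysis (PPTS, acetone/water, rt) then unmasks it in the absence of any oxidant, and the same 6-exo closure should deliver 24.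

2. Step 15. Substitution at the hindered oxyphosphonium centre by a weakly acidic dienoic acid may be slow, so that elimination or acylation of the hydrazine by-product takes over. The fallback sets out from 28 and returns at 33. Mitsunobu inversion with the more acidic 4-nitrobenzoic acid (PPh3, DIAD, toluene) should give tert-butyl (2S,3R,4aS,5S,8aR)-2-methyl-3-[(4-nitrobenzoyl)oxy]-5-[(5R)-5-(TBSO)octyl]octahydroquinoline-1(2H)-carboxylate F2. Methanolysis (K2CO3, MeOH) frees tert-butyl (2S,3R,4aS,5S,8aR)-3-hydroxy-2-methyl-5-[(5R)-5-(TBSO)octyl]octahydroquinoline-1(2H)-carboxylate F3, which is acylated with retention by 32 under Yamaguchi conditions (2,4,6-trichlorobenzoyl chloride, Et3N, DMAP, toluene) to give 33.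

3. Step 5. Competing 1,2-addition of the Grignard reagent and imperfect enantiocontrol with the long functionalised chain may lower yield and optical purity, and proton transfer between the magnesium enolate and the alkylated ketone may lead to regioisomeric or double allylation. The fallback sets out from 4 and returns at 14. Commercial 6,7-dihydro-1-benzofuran-4(5H)-one F4 is converted (KHMDS, PhNTf2, THF, −78 °C) into 6,7-dihydro-1-benzofuran-4-yl trifluoromethanesulfonate F5. Alkene 4 is hydroborated with 9-BBN-H to the borane 5, as in the first half of step 3. Without oxidation, 5 is coupled with F5 (Pd(dppf)Cl2, K3PO4, THF/DMF/H2O, 60 °C; B-alkyl Suzuki–Miyaura) to give 4-[(5R)-5-(TBSO)octyl]-6,7-dihydro-1-benzofuran F6. Asymmetric hydrogenation of this cyclic trisubstituted aryl-type alkene ([Ir(cod)(L)]BArF with a phosphinooxazoline ligand L, H2 50 bar, CH2Cl2; ligand antipode selected for the 4S centre) should then give 14.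

**Further compounds**
F1 | step 10 | tert-butyl N-[(1S)-1-{(4S)-2,7a-dimethoxy-4-[(5R)-5-(TBSO)octyl]-2,4,5,6,7,7a-hexahydro-1-benzofuran-2-yl}ethyl]carbamate (ketal epimers) | C[C@H](NC(=O)OC(C)(C)C)C1(OC)C=C2[C@@H](CCCC[C@H](O[Si](C)(C)C(C)(C)C)CCC)CCCC2(OC)O1
F2 | step 15 | tert-butyl (2S,3R,4aS,5S,8aR)-2-methyl-3-[(4-nitrobenzoyl)oxy]-5-[(5R)-5-(TBSO)octyl]octahydroquinoline-1(2H)-carboxylate | O=C(O[C@@H]1C[C@H]2[C@@H](CCCC[C@H](O[Si](C)(C)C(C)(C)C)CCC)CCC[C@H]2N(C(=O)OC(C)(C)C)[C@H]1C)c1ccc(cc1)[N+](=O)[O-]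
F3 | step 15 | tert-butyl (2S,3R,4aS,5S,8aR)-3-hydroxy-2-methyl-5-[(5R)-5-(TBSO)octyl]octahydroquinoline-1(2H)-carboxylate | O[C@@H]1C[C@H]2[C@@H](CCCC[C@H](O[Si](C)(C)C(C)(C)C)CCC)CCC[C@H]2N(C(=O)OC(C)(C)C)[C@H]1C
F4 | step 5 | 6,7-dihydro-1-benzofuran-4(5H)-one | O=C1CCCc2occc12
F5 | step 5 | 6,7-dihydro-1-benzofuran-4-yl trifluoromethanesulfonate | O=S(=O)(OC1=CCCc2occc12)C(F)(F)F
F6 | step 5 | 4-[(5R)-5-(TBSO)octyl]-6,7-dihydro-1-benzofuran | CCC[C@@H](O[Si](C)(C)C(C)(C)C)CCCCC1=CCCc2occc12
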